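The ratio of initiator to free monomer charged is 0.100, and it is the same in the earlier runs. My own assumption is that each initiator takes one monomer into a chain as it reacts. The ratio then gives a bound from below on the monomer in chains once the initiator has reacted: the initiator floor, one monomer in chains per initiator charged, 10.0 %.

| flask | free monomer | transfer agent | capture agent | initiator | temperature | remark | time |
|---|---|---|---|---|---|---|---|
| gamma | 0.35 M | 0.0105 M | 0.052 M | 35 mM | 55 °C | run made earlier |  |
| zeta | 0.35 M | 0.0105 M | 0.079 M | 35 mM | 90 °C | run made earlier |  |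
| Friday's | 0.35 M | 0.0105 M | 0.105 M | 35 mM | 90 °C |  | 1.5 h |
| Saturday's | 0.35 M | 0.0105 M | 0.105 M | 35 mM | 120 °C |  | 1.5 h |
| Thursday's | 0.35 M | 0.0105 M | 0.105 M | 35 mM | 60 °C |  | 1.5 h |

gamma run (percent of the free monomer charged)

| time / h | monomer in chains / % | free monomer / % |
|---|---|---|
| 0.833 | 18.7 | 78.5 |
| 1.00 | 21.0 | 77.3 |
| 2.00 | 30.6 | 70.5 |
| 3.00 | 37.9 | 63.1 |
| 5.00 | 45.8 | 54.9 |
| 8.00 | 51.2 | 47.3 |
| 12.0 | 56.9 | 41.3 |

zeta run (percent of the free monomer charged)

| time / min | monomer in chains / % | free monomer / % |
|---|---|---|
| 15.0 | 22.2 | 77.6 |
| 30.0 | 24.7 | 75.4 |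
| 50.0 | 24.8 | 75.2 |
| 60.0 | 26.8 | 74.2 |
| 80.0 | 25.1 | 74.2 |
| 90.0 | 25.2 | 75.4 |
| 120 | 26.1 | 74.4 |

(standard deviation of a reading: 1 percentage point)

- the best flask by amount of monomer in chains, in percent of the free monomer charged; "all alike" if 1.5 percentage points covers them all (Friday's / Saturday's / Thursday's / all alike)
- amount of monomer in chains at the end, in percent of the free monomer charged, Friday's
- amount of monomer in chains at the end, in percent of the free monomer charged, Saturday's
- amount of monomer in chains at the end, in percent of the free monomer charged, Thursday's

- the numbers in the tables scatter with a standard deviation of 1 percentage point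

The bound from above for Friday's comes from the zeta run, which at 90 °C stands still within the scatter: it shows 24.7 % after 30.0 min and 26.1 % after 120 min, a gain of 1.4 points against a scatter of 1 point. Friday's has the same temperature and more [capture agent], so it should stop lower. If the excess over the floor goes inversely with [capture agent], Friday's ends near 22.1 %.

Scaled the same way to the gamma run's [capture agent], zeta's excess comes to 24 points. Yet gamma, at 55 °C, shows 47 points after 12.0 h, so cooling appears to raise the excess and heating to lower it. Saturday's, at 120 °C, should therefore lie between the floor and my figure for Friday's, and I take the middle, 16.1 %. For Thursday's, at 60 °C, I take as a rough estimate gamma's level at the same time, the mean of its readings at 1.00 h and 2.00 h, 25.8 %, although gamma differs from Thursday's in both temperature and [capture agent]. That puts Thursday's first.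

The forecast gave 22 % for Thursday's, 19 % for Friday's and 9 % for Saturday's, with Thursday's best, holding that “Hotter means a lower limit”. Its Saturday's value stands below the floor, outside the bracket.

The flasks end at 26.4 % for Thursday's, 21.4 % for Friday's and 15.8 % for Saturday's, so Thursday's is best.

    free monomer + initiator → living end + monomer in chains (k = 0.0380 L mol⁻¹ s⁻¹, Ea = 71.0 kJ mol⁻¹)
    free monomer + living end → monomer in chains + living end, rate k2*[living end]*[free monomer] (k = 0.00323 L mol⁻¹ s⁻¹, Ea = 53.0 kJ mol⁻¹)
    living end + transfer agent → dead chain (kL = 0.249 L mol⁻¹ s⁻¹, Ea = 51.0 kJ mol⁻¹)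
    2 living end ⇌ resting dimer, settled at all times (K = 11.0 L mol⁻¹, ΔH = −12.0 kJ mol⁻¹)
    living end + capture agent → trapped intermediate (k = 0.00276 L mol⁻¹ s⁻¹, Ea = 81.0 kJ mol⁻¹)
    (constants at 60 °C)

The first step of the scheme puts one monomer into chains per initiator, and Saturday's, with 0 % of its initiator left, stands above the floor by a factor of 1.58. A neighbour of Saturday's, charged with 0.060 M of initiator, has a floor of 17.1 %, and Saturday's factor on that floor gives 27.0 %. That neighbour, with 0 % of its initiator left, ends at 29.4 %.

The earlier runs and the new flask are calculated on assumed constants; noise was put on by code.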